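**Plan**

- Retrosynthesis: (a) remove a pivalate from the C6 oxygen; (b) cut C4–C4a, which opens the pyran ring to an aryl 1,1-dialkylprop-2-ynyl ether, an isomer of the chromene; (c) cut O1–C8a to a tertiary propargylic alcohol and an aryliodonium salt; (d) take the alkyne back to a 2,3-epoxy chloride of phytol.
- Forward: the benzene ring is bought, the C20 chain comes from natural (E)-phytol, the tertiary alcohol is O-arylated, the pyran ring closes last by gold-catalysed 6-endo-dig hydroarylation, then the ester is cleaved.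
- Enabling feature: C2 carries O1, so opening at C4–C4a leaves the stereocentre in an open-chain O1–C2–C3≡C4 unit; on the benzene ring C8 bears a methyl group, so C4a is the only free carbon ortho to O1 and closure can go nowhere else.
- Stereochemistry: C4′ and C8′ are those of natural phytol; C2 is set by Sharpless epoxidation of phytol with the L-(+)-tartrate, and the C–O bond made there is never broken again.

Key step: step 7

Assumption: the SMILES is read as (2S,4′R,8′R), i.e. the side-chain centres of natural phytol and the C2 epimer of the natural tocopherol series, so C2 has to be set by a reagent and cannot be taken from a natural chromanol.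

**Step 1**
Reactants: 1 natural phytol, (2E,7R,11R)-3,7,11,15-tetramethylhexadec-2-en-1-ol
Product: 2 [(2S,3S)-3-methyl-3-[(4R,8R)-4,8,12-trimethyltridecyl]oxiran-2-yl]methanol
Conditions: Ti(OiPr)4 (5 mol%), L-(+)-diethyl tartrate (7 mol%), t-BuOOH, 4 Å molecular sieves, CH2Cl2, −20 °C
Reagents that add atoms: tert-butyl hydroperoxide CC(C)(C)OO
Why: Sharpless asymmetric epoxidation: the titanium tartrate complex binds the allylic hydroxyl and delivers oxygen to one alkene face under reagent control, which for an (E)-3,3-disubstituted allylic alcohol of the geraniol type with the L-(+)-tartrate should give the (2S,3S)-epoxide and so sets the future C2 centre, the distant C7 and C11 centres having no say.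

**Step 2**
Reactants: 2 [(2S,3S)-3-methyl-3-[(4R,8R)-4,8,12-trimethyltridecyl]oxiran-2-yl]methanol
Product: 3 (2R,3S,7R,11R)-1-chloro-2,3-epoxy-3,7,11,15-tetramethylhexadecane
Conditions: PPh3, CCl4, NaHCO3, reflux
Reagents that add atoms: carbon tetrachloride ClC(Cl)(Cl)Cl
Why: Appel reaction of a primary alcohol under buffered, neutral conditions that a trisubstituted epoxide should tolerate; no stereocentre is touched (the descriptor at C2 changes only because CH2Cl now outranks C3).

**Step 3**
Reactants: 3 (2R,3S,7R,11R)-1-chloro-2,3-epoxy-3,7,11,15-tetramethylhexadecane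
Product: 4 (3S,7R,11R)-3,7,11,15-tetramethylhexadec-1-yn-3-ol
Conditions: LDA (3.2 equiv), THF, −40 → −20 °C; then NH4Cl aq.
Reagents that add atoms: none
Why: Base-induced fragmentation of a 2,3-epoxy chloride: lithiation next to chlorine and β-elimination open the epoxide at the C2–O bond, a second dehydrochlorination gives the terminal alkyne, and the C3–O bond is carried over with its configuration unchanged.

**Step 4**
Reactants: 5 4-iodo-2,5-dimethylphenol
Product: 6 4-iodo-2,5-dimethylphenyl 2,2-dimethylpropanoate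
Conditions: t-BuCOCl, Et3N, DMAP (cat.), CH2Cl2, 0 °C → rt
Reagents that add atoms: pivaloyl chloride CC(C)(C)C(Cl)=O
Why: Acylation of a phenol (nucleophilic acyl substitution); the pivalate masks the future C6 hydroxyl, makes the ring less electron-rich for the iodine chemistry that follows and can be removed with mild base at the end.

**Step 5**
Reactants: 6 4-iodo-2,5-dimethylphenyl 2,2-dimethylpropanoate
Product: 8 [2,5-dimethyl-4-(pivaloyloxy)phenyl](2,4,6-trimethoxyphenyl)iodonium 4-methylbenzenesulfonate, via hydroxy(tosyloxy)iodoarene 7 (not isolated)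
Conditions: m-CPBA, TsOH·H2O, MeCN, 55 °C; then 1,3,5-trimethoxybenzene, 55 °C
Reagents that add atoms: 4-methylbenzenesulfonic acid Cc1ccc(cc1)S(O)(=O)=O; 1,3,5-trimethoxybenzene COc1cc(OC)cc(OC)c1
Why: One-pot synthesis of an unsymmetrical diaryliodonium salt: the peracid oxidises the aryl iodide to a trivalent iodine hydroxy tosylate, which then substitutes the very electron-rich trimethoxybenzene (electrophilic aromatic substitution by iodine) to give a salt whose trimethoxyphenyl group is not transferred.

**Step 6**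
Reactants: 4 (3S,7R,11R)-3,7,11,15-tetramethylhexadec-1-yn-3-ol; 8 [2,5-dimethyl-4-(pivaloyloxy)phenyl](2,4,6-trimethoxyphenyl)iodonium 4-methylbenzenesulfonate
Product: 10 2,5-dimethyl-4-{[(3S,7R,11R)-3,7,11,15-tetramethylhexadec-1-yn-3-yl]oxy}phenyl 2,2-dimethylpropanoate, via sodium alkoxide 9 (not isolated)
Conditions: NaH (1.05 equiv), toluene, 0 °C → rt; then 8 (1.2 equiv), rt
Reagents that add atoms: none
Why: Metal-free O-arylation of a tertiary alkoxide with a diaryliodonium salt (ligand exchange at iodine, then ligand coupling): the oxygen should be arylated by the less electron-rich, ortho-methylated ring while the trimethoxyphenyl group leaves as its iodide, and since the bond formed is O–C(aryl) the C2 centre keeps its configuration.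

**Step 7**
Reactants: 10 2,5-dimethyl-4-{[(3S,7R,11R)-3,7,11,15-tetramethylhexadec-1-yn-3-yl]oxy}phenyl 2,2-dimethylpropanoate
Product: 11 (2S)-2,5,8-trimethyl-2-[(4R,8R)-4,8,12-trimethyltridecyl]-2H-chromen-6-yl 2,2-dimethylpropanoate
Conditions: Ph3PAuNTf2 (3 mol%), CH2Cl2, rt
Reagents that add atoms: none
Why: The cationic monovalent gold centre binds the terminal alkyne of 10 and makes C4 (target numbering) electrophilic; the arene carbon ortho to O1 attacks it in a Friedel–Crafts sense, and rearomatisation followed by protodeauration leaves the C3=C4 double bond, so the step is a pure isomerisation. The closest known reaction type is the gold-catalysed intramolecular hydroarylation (cycloisomerisation) of aryl 1,1-dialkylprop-2-ynyl ethers to 2,2-dialkyl-2H-chromenes. The pyran ring closes in the 6-endo-dig mode by formation of the C4–C4a bond. No stereocentre is formed, and C2 should keep its configuration because none of its four bonds is broken, in contrast to the thermal Claisen route to chromenes, which passes through a planar C2. The step needs attack at C4a only and 6-endo over 5-exo closure: the C8 methyl blocks the other ortho position, O1 makes C4a the most nucleophilic free carbon, and the inductive pull of O1 on the internal alkyne carbon together with the strain of a 3-methylene-2,3-dihydrobenzofuran disfavours 5-exo attack. Room temperature and the non-coordinating NTf2 counter-ion should keep ionisation of the tertiary propargylic C–O bond from competing.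

**Step 8**
Reactants: 11 (2S)-2,5,8-trimethyl-2-[(4R,8R)-4,8,12-trimethyltridecyl]-2H-chromen-6-yl 2,2-dimethylpropanoate
Product: 12 (2S)-2,5,8-trimethyl-2-[(4R,8R)-4,8,12-trimethyltridecyl]-2H-chromen-6-ol
Conditions: K2CO3 (0.5 equiv), MeOH/THF, rt, under argon
Reagents that add atoms: none
Why: Methanolysis (transesterification) of an aryl ester, easy because phenoxide is a good leaving group, under conditions that leave the chromene double bond and all three stereocentres alone; air is kept out because the product is an electron-rich, tocopherol-like phenol.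

**Compound list**

1 | natural phytol, (2E,7R,11R)-3,7,11,15-tetramethylhexadec-2-en-1-ol | OC/C=C(\C)CCC[C@H](C)CCC[C@H](C)CCCC(C)C | starting material
2 | [(2S,3S)-3-methyl-3-[(4R,8R)-4,8,12-trimethyltridecyl]oxiran-2-yl]methanol | OC[C@@H]1O[C@@]1(C)CCC[C@H](C)CCC[C@H](C)CCCC(C)C | intermediate
3 | (2R,3S,7R,11R)-1-chloro-2,3-epoxy-3,7,11,15-tetramethylhexadecane | ClC[C@@H]1O[C@@]1(C)CCC[C@H](C)CCC[C@H](C)CCCC(C)C | intermediate
4 | (3S,7R,11R)-3,7,11,15-tetramethylhexadec-1-yn-3-ol | O[C@@](C)(CCC[C@H](C)CCC[C@H](C)CCCC(C)C)C#C | intermediate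
5 | 4-iodo-2,5-dimethylphenol | Cc1cc(I)c(C)cc1O | starting material
6 | 4-iodo-2,5-dimethylphenyl 2,2-dimethylpropanoate | Cc1cc(I)c(C)cc1OC(=O)C(C)(C)C | intermediate
7 | 4-[hydroxy(tosyloxy)iodo]-2,5-dimethylphenyl 2,2-dimethylpropanoate | Cc1ccc(cc1)S(=O)(=O)OI(O)c1cc(C)c(OC(=O)C(C)(C)C)cc1C | intermediate (not isolated)
8 | [2,5-dimethyl-4-(pivaloyloxy)phenyl](2,4,6-trimethoxyphenyl)iodonium 4-methylbenzenesulfonate | COc1cc(OC)c([I+]c2cc(C)c(OC(=O)C(C)(C)C)cc2C)c(OC)c1.Cc1ccc(cc1)S(=O)(=O)[O-] | intermediate
9 | sodium (3S,7R,11R)-3,7,11,15-tetramethylhexadec-1-yn-3-olate | [Na+].[O-][C@@](C)(CCC[C@H](C)CCC[C@H](C)CCCC(C)C)C#C | intermediate (not isolated)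
10 | 2,5-dimethyl-4-{[(3S,7R,11R)-3,7,11,15-tetramethylhexadec-1-yn-3-yl]oxy}phenyl 2,2-dimethylpropanoate | Cc1cc(OC(=O)C(C)(C)C)c(C)cc1O[C@@](C)(CCC[C@H](C)CCC[C@H](C)CCCC(C)C)C#C | intermediate
11 | (2S)-2,5,8-trimethyl-2-[(4R,8R)-4,8,12-trimethyltridecyl]-2H-chromen-6-yl 2,2-dimethylpropanoate | Cc1cc(OC(=O)C(C)(C)C)c(C)c2c1O[C@@](C)(CCC[C@H](C)CCC[C@H](C)CCCC(C)C)C=C2 | intermediate
12 | (2S)-2,5,8-trimethyl-2-[(4R,8R)-4,8,12-trimethyltridecyl]-2H-chromen-6-ol | Cc1cc(O)c(C)c2c1O[C@@](C)(CCC[C@H](C)CCC[C@H](C)CCCC(C)C)C=C2 | target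

**Step count**

Total: 8 steps. Longest linear sequence: 6 steps (steps 1, 2, 3, 6, 7, 8; 1 → 2 → 3 → 4 → 10 → 11 → 12).

**Steps most likely to fail**

Step 6. The hindered tertiary alkoxide may act as a base on the iodonium salt (deprotonation next to iodine, aryne formation and loss of regiochemical fidelity), may take up the pivaloyl group, or may couple too slowly. The fallback makes the ether bond the other way round, with the phenol as nucleophile and a π-allyl unit as electrophile (Tsuji–Trost asymmetric allylic etherification); it sets out from 1 and comes back at 10. Compound 1 is converted with methyl chloroformate and pyridine into methyl (2E,7R,11R)-3,7,11,15-tetramethylhexadec-2-en-1-yl carbonate F1. Commercial 2,5-dimethylbenzene-1,4-diol is mono-acylated (t-BuCOCl, pyridine) to 4-hydroxy-2,5-dimethylphenyl 2,2-dimethylpropanoate F2. Pd2(dba)3·CHCl3 and the enantiomer of N,N′-(cyclohexane-1,2-diyl)bis[2-(diphenylphosphino)benzamide] that leads to the 3S product should join F1 and F2 at the tertiary allyl terminus. The ligand enantiomer is to be assigned by comparison with 10 from the main route. The product is 2,5-dimethyl-4-{[(3S,7R,11R)-3,7,11,15-tetramethylhexadec-1-en-3-yl]oxy}phenyl 2,2-dimethylpropanoate F3, in which C2 is set by the catalyst. Lemieux–Johnson cleavage of the vinyl group (OsO4 cat., NaIO4, 2,6-lutidine, dioxane/H2O) should give the non-epimerisable aldehyde 4-{[(2S,6R,10R)-2,6,10,14-tetramethyl-1-oxopentadecan-2-yl]oxy}-2,5-dimethylphenyl 2,2-dimethylpropanoate F4. Lithiated trimethylsilyldiazomethane (Me3SiCHN2, n-BuLi, THF, −78 °C, Colvin rearrangement) should then turn F4 into 10.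

Step 7. The Lewis-acidic catalyst may ionise the tertiary propargylic C–O bond or open a [3,3] pathway, both of which erode the configuration at C2, or it may be tied up as a gold acetylide. The fallback closes the pyran ring at the other bond, O1–C8a, by intramolecular Buchwald–Hartwig etherification; it sets out from 4 and comes back at 11. 4-Hydroxy-2,5-dimethylphenyl 2,2-dimethylpropanoate F2 (made as above) is iodinated ortho to the hydroxyl (N-iodosuccinimide, MeCN) to 4-hydroxy-3-iodo-2,5-dimethylphenyl 2,2-dimethylpropanoate F5. Tf2O and pyridine convert it into 3-iodo-2,5-dimethyl-4-[(trifluoromethanesulfonyl)oxy]phenyl 2,2-dimethylpropanoate F6. Sonogashira coupling of 4 at the C–I bond (PdCl2(PPh3)2, CuI, Et3N, rt) should give 3-[(3S,7R,11R)-3-hydroxy-3,7,11,15-tetramethylhexadec-1-yn-1-yl]-2,5-dimethyl-4-[(trifluoromethanesulfonyl)oxy]phenyl 2,2-dimethylpropanoate F7. Semi-hydrogenation (H2, Pd/CaCO3 poisoned with Pb(OAc)2, quinoline, Lindlar conditions) should give 3-[(1Z,3S,7R,11R)-3-hydroxy-3,7,11,15-tetramethylhexadec-1-en-1-yl]-2,5-dimethyl-4-[(trifluoromethanesulfonyl)oxy]phenyl 2,2-dimethylpropanoate F8. Zerovalent palladium with a bulky biaryl phosphine (Pd2(dba)3, 2-di-tert-butylphosphino-2′,4′,6′-triisopropylbiphenyl, K3PO4, toluene, 80 °C) should then join the tertiary alkoxide to C8a with loss of triflate and give 11, again without breaking a bond at C2.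

Step 3. The second elimination may stall at the chloroalkene, or the base may attack the epoxide or the primary chloride. The fallback builds the triple bond after the ether bond instead; it sets out from 3 and comes back at 10. Zn and NaI in MeOH (reductive elimination of the epoxy halide) should give (3S,7R,11R)-3,7,11,15-tetramethylhexadec-1-en-3-ol F9 with the C3–O bond intact. Its sodium alkoxide is arylated with 8 as in step 6 to 2,5-dimethyl-4-{[(3S,7R,11R)-3,7,11,15-tetramethylhexadec-1-en-3-yl]oxy}phenyl 2,2-dimethylpropanoate F3. This is cleaved to 4-{[(2S,6R,10R)-2,6,10,14-tetramethyl-1-oxopentadecan-2-yl]oxy}-2,5-dimethylphenyl 2,2-dimethylpropanoate F4 and homologated to 10 as described for step 6.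

**Further compounds**

F1 | step 6 | methyl (2E,7R,11R)-3,7,11,15-tetramethylhexadec-2-en-1-yl carbonate | COC(=O)OC/C=C(\C)CCC[C@H](C)CCC[C@H](C)CCCC(C)C
F2 | step 6 | 4-hydroxy-2,5-dimethylphenyl 2,2-dimethylpropanoate | Cc1cc(OC(=O)C(C)(C)C)c(C)cc1O
F3 | step 6 | 2,5-dimethyl-4-{[(3S,7R,11R)-3,7,11,15-tetramethylhexadec-1-en-3-yl]oxy}phenyl 2,2-dimethylpropanoate | Cc1cc(OC(=O)C(C)(C)C)c(C)cc1O[C@@](C)(CCC[C@H](C)CCC[C@H](C)CCCC(C)C)C=C
F4 | step 6 | 4-{[(2S,6R,10R)-2,6,10,14-tetramethyl-1-oxopentadecan-2-yl]oxy}-2,5-dimethylphenyl 2,2-dimethylpropanoate | Cc1cc(OC(=O)C(C)(C)C)c(C)cc1O[C@@](C)(CCC[C@H](C)CCC[C@H](C)CCCC(C)C)C=O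
F5 | step 7 | 4-hydroxy-3-iodo-2,5-dimethylphenyl 2,2-dimethylpropanoate | Cc1cc(OC(=O)C(C)(C)C)c(C)c(I)c1O
F6 | step 7 | 3-iodo-2,5-dimethyl-4-[(trifluoromethanesulfonyl)oxy]phenyl 2,2-dimethylpropanoate | Cc1cc(OC(=O)C(C)(C)C)c(C)c(I)c1OS(=O)(=O)C(F)(F)F
F7 | step 7 | 3-[(3S,7R,11R)-3-hydroxy-3,7,11,15-tetramethylhexadec-1-yn-1-yl]-2,5-dimethyl-4-[(trifluoromethanesulfonyl)oxy]phenyl 2,2-dimethylpropanoate | Cc1cc(OC(=O)C(C)(C)C)c(C)c(C#C[C@@](C)(O)CCC[C@H](C)CCC[C@H](C)CCCC(C)C)c1OS(=O)(=O)C(F)(F)F
F8 | step 7 | 3-[(1Z,3S,7R,11R)-3-hydroxy-3,7,11,15-tetramethylhexadec-1-en-1-yl]-2,5-dimethyl-4-[(trifluoromethanesulfonyl)oxy]phenyl 2,2-dimethylpropanoate | Cc1cc(OC(=O)C(C)(C)C)c(C)c(/C=C\[C@@](C)(O)CCC[C@H](C)CCC[C@H](C)CCCC(C)C)c1OS(=O)(=O)C(F)(F)F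
F9 | step 3 | (3S,7R,11R)-3,7,11,15-tetramethylhexadec-1-en-3-ol | O[C@@](C)(CCC[C@H](C)CCC[C@H](C)CCCC(C)C)C=C
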